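I began with the easy step, the last noon reading of substrate, taking the one proposed step that consumes it, substrate + partner to intermediate + by-product, as first order in each.

| setting | noon | birch | larch |
|---|---|---|---|
| substrate | 0.30 M | 0.30 M | 0.30 M |
| partner | 0.27 M | 0.240 M | 0.290 M |
| remark | run made earlier |  |  |
| time |  | 80 min | 80 min |

noon run (percent of the substrate charged)

| time / min | intermediate / % | side product / % | substrate / % | target / % |
|---|---|---|---|---|
| 5.00 | 2.7 | 0.3 | 97.5 | 0.1 |
| 15.0 | 6.5 | 0.9 | 93.1 | 0.1 |
| 25.0 | 9.8 | 1.7 | 88.9 | 0 |
| 40.0 | 12.9 | 3.1 | 83.8 | 0.2 |

(readings scatter by 0.3 percentage points)

- steps that have been proposed: intermediate -> target; intermediate -> side product; substrate + partner -> intermediate + by-product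

- which of these there is most of at the end, counted by the substrate in it, birch (intermediate / substrate / target / side product)
- which of these there is most of at the end, counted by the substrate in it, larch (intermediate / substrate / target / side product)
- amount of the one of these that there is most of at the end, in percent of the substrate charged, birch
- amount of the one of these that there is most of at the end, in percent of the substrate charged, larch

The bench rule for such a step is to hold [partner] at a fixed value and let [substrate] decay exponentially, the pseudo-first-order treatment. At 40.0 min the noon run showed 83.8% of its substrate, and since partner falls one for one with substrate, I took the midpoint of its fall, 0.246 M, as the fixed value. That gave, as a reading carrying the scatter of the noon run, the pair constant k, the fractional loss of substrate per minute for each mole per litre of partner present, 0.0180 M⁻¹ min⁻¹.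

Holding [partner] at its charge for 80 min gave 70.8% of substrate left in birch and 65.9% in larch. But the rule wants the substrate charge far below the partner charge, and here it lies above it , the ratio being 1.25 in birch and 1.03 in larch. The birch answer would itself consume 36.5% of that flask's partner. My repair was a second pass with the midpoint again, 0.196 M for birch and 0.239 M for larch, which gave 75.4% and 70.9%. By this estimate the intermediate, target and side product together held 24.6% in birch and 29.1% in larch, so I answered substrate for both flasks .

The forecast, a little below mine , named substrate at 74.8% for birch and substrate at 70.3% for larch, holding that “The substrate loss fits a rate second order overall, first order in both substrate and partner”. The flasks gave substrate at 74.1% in birch and substrate at 69.6% in larch.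

    intermediate → target (k = 8.50 × 10⁻⁴ min⁻¹)
    intermediate → side product (k = 0.0100 min⁻¹)
    substrate + partner → intermediate + by-product (k = 0.0190 M⁻¹ min⁻¹)

The neighbouring flask is birch with 0.96 M of partner, read at the same time, so its ratio of substrate to partner is 0.312. With the same k, the plain rule gives 25.1%, and the midpoint 0.848 M gives 29.5%. That midpoint is 88.3% of the charge, against 81.8% in birch. The flask shows 28.5% of substrate, and there the intermediate holds most, at 42.9%.

(The numbers in the tables were computed from invented constants; scatter was added.)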